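(Its constants are invented.)

Count what each lost catalyst costs.

    starting material + free catalyst ⇌ catalyst intermediate A (K1 = 450 L mol⁻¹, k1 = 140 L mol⁻¹ min⁻¹)
    catalyst intermediate B → free catalyst + second product (k2 = 49 min⁻¹)
    catalyst intermediate A + capture agent → trapped intermediate (k3 = 59 L mol⁻¹ min⁻¹)
    second substrate + free catalyst ⇌ catalyst intermediate B (K4 = 42 L mol⁻¹, k4 = 110 L mol⁻¹ min⁻¹)
    catalyst intermediate A → free catalyst + target (k5 = 3.2 min⁻¹)

starting material 33 mM; second substrate 33.0 mM; capture agent 9.90 mM; free catalyst 2.4 mM

* the form that holds most of the catalyst when 50 % of the starting material are converted (catalyst intermediate A / trapped intermediate / catalyst intermediate B / free catalyst)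
* its share of the catalyst then

Catalyst intermediate A has two ways forward. It releases target at 3.2 min⁻¹, which frees the catalyst, or it meets capture agent, at 59 L mol⁻¹ min⁻¹ times the capture agent concentration T, and that catalyst leaves the round. We call n the target made per catalyst trapped (the partition ratio): the release constant over the capture constant times T. At the charge n = 5.48. The step back to starting material and the visits to catalyst intermediate B shift when these events happen, but they do not enter this ratio.

On a first round we hold n there. The 2.4 mM of catalyst then gives 13.1 mM of target, and each trapped catalyst also holds one starting material, so 15.5 mM is consumed. That is less than the 16.5 mM that half conversion requires, so on this round the flask stops short of the mark.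

But each capture uses up one capture agent, so T falls to 7.50 mM and n rises to 7.23. Going round again, we sum n along that fall. The target is 54.2 mM times the logarithm of the ratio of T at the start to T at the end, which gives 15.1 mM. The total consumed becomes 17.5 mM, which is more than the mark by 0.958 mM.

So on this round the flask does reach the mark, and we take that margin as what the catalyst still live there has yet to consume. Each live catalyst takes about 7.23 target plus one for itself, so we reckon about 0.116 mM still live. We therefore commit to trapped intermediate, at 95.2 % of the catalyst, more than the live forms together.

The forecast names trapped intermediate at 95 %, on the ground that “Capture therefore acts as stoichiometric deactivation”. The simulation reaches the mark at 0.247 h with trapped intermediate at 94.9 %, against our 95.2 %.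

The rate of making target at that conversion, 8.71 mM h⁻¹, is low because the catalyst has been captured: in the run without the capture step it is 20.9 times the actual one. In this flask, at 1.00 h, target stands at 45.6 % of the starting material charged, with trapped intermediate at >99.9 % of the catalyst. That makes 6.27 target per catalyst charged, more than the 5.48 at the charge and less than the 7.23 at the end of capture.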